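I began with an easy step, adding up the last cedar reading. At 4.00 d substrate read 0%, and substrate, product and intermediate B together made 101% of the charge. So I expected the end state to be a division of the charge between intermediate B and product.

| flask | substrate | remark | time |
|---|---|---|---|
| cedar | 0.20 M | the very flask that is asked about, followed so far |  |
| elm | 0.10 M | run made earlier |  |
| flask | 0.20 M |  | 8.0 d |

- cedar (time / d: substrate / %, product / %, intermediate B / %): 0.333: 2.4, 11.7, 61.9; 0.500: 0, 16.5, 73.1; 0.833: 0, 20.6, 78.1; 1.04: 0, 21.4, 77.8; 1.67: 0, 21.4, 79.0; 2.50: 0.3, 20.8, 79.2; 4.00: 0, 21.1, 79.4
- elm (time / d: substrate / %, product / %, intermediate B / %): 0.333: 2.5, 10.5, 62.6; 0.833: 0, 20.0, 78.0; 1.67: 0, 20.5, 78.8; 2.50: 0, 21.9, 79.3; 3.00: 0.2, 21.4, 78.1; 4.00: 0, 20.5, 78.3; 6.00: 0, 22.1, 78.8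

(standard deviation of a reading: 0.5 percentage points)

- the earlier runs were read with a standard deviation of 0.5 percentage points
- the reaction counts as stopped when no species that holds the substrate changes by six tenths of a point or more over the second half of the time

- which holds at 8.0 d: what has brought the reaction to rest, or that it has not come to rest (forward and back rates have come level / it is still moving / all of the substrate has reacted)
- conversion of substrate at 8.0 d
- amount of product at 8.0 d, in percent of the substrate charged
- amount of intermediate B at 8.0 d, in percent of the substrate charged

I pictured two extremes. In the first, product forms one way from intermediate B, and the charge ends entirely as product. In the second, the two are level from the first moment, and their ratio stands still from the start. Cedar lay between them, and late on close to the second. Its ratio of product to intermediate B read 0.189 at 0.333 d and 0.266 at 4.00 d, so it had not stood still from the start. But later product differed by 0.3 percentage points between 1.67 d and 4.00 d, less than the scatter of 0.5 points, with 79.4% of intermediate B standing by.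

Pooling the last three readings of cedar and elm, product over intermediate B came to 0.269. I call this reading R, the end ratio, product over intermediate B at rest, an equilibrium constant if the step runs both ways. Elm had half of cedar's charge and showed a like plateau in its readings. Product's share of the charge is then R/(1+R), which gave me 21.2% product and 78.8% intermediate B at 8.0 d.

The forecast gave forward and back rates have come level, conversion 100%, product 21.2% and intermediate B 78.8%. It read the plateau as “not exhaustion of the substrate”.

    intermediate B ⇌ product (K = 0.270, k = 0.0770 /h)
    substrate → intermediate A (k = 0.480 /h)
    intermediate A → intermediate B (k = 0.240 /h)

Cedar at 8.0 d gave all of the substrate has reacted, with 0% of the substrate left, conversion 100%, product 21.3% and intermediate B 78.7%. The forecast's amounts stood, but its ending did not. Carried to the neighbouring flask charged with 0.34 M, my share of 21.2% stood beside the 21.3% product that flask ended at, with 78.7% intermediate B. Cedar had come to rest, moving 0 points over the second half of the time. Left until 80.0 d, its product changed by 0 points, and it stood at 21.3% beside 78.7% intermediate B.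

The runs were generated by integration on assumed constants.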